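**Numbering used throughout.** 1–7 ring-A branch (7 = silyl triflate); 8–14 ring-B branch (14 = propiolic acid); 15 and 16 transient species of the key step; 17 flavone from the key step; 18–24 late stage; 25 target. Compounds 3, 13, 15, 16, 19 and 23 are not isolated. Flavone numbering (O1, C2, C3, C4, C4a, C5–C8, C8a; ring-B positions primed) is used for every chromenone.

## Analysis of the target

Compound 25 is a flavonol: benzene ring A is fused to the 4-pyranone ring C (O1, C2, C3, C4, C4a, C8a), which carries aryl ring B at C2. It has no stereocentre, so the whole problem is one of oxygenation pattern. Seven oxygen substituents must be told apart: four free hydroxyls (C3, C5, C3', C5') and three methyl ethers (C7, C8, C4'). Ring A is pentasubstituted, with oxygen on C5, C7, C8 and C8a, whereas ring B is the symmetric 3,5-dihydroxy-4-methoxyphenyl group. The 3-hydroxy-4-pyranone enol is easily oxidised in base and air, and the C5-OH/C8-OMe pair is a hydroquinone monoether whose 5,8-diol forerunner goes readily to the quinone. The methyl ethers must survive every deprotection, which rules out strong Lewis acids at the end. The difficulty is to build the crowded ring A regioselectively and to differentiate its oxygens while the B-ring phenols stay masked. The strategy rests on the fact that O1 and the C4 carbonyl sit on the neighbouring ring-A carbons C8a and C4a. These are the two carbons of an aryne, one of which can take a nucleophilic oxygen and the other an acyl group, and the C5 oxygen next to C4a is placed to polarise that aryne.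

## Retrosynthetic reasoning

**25 to 24.** The three O–benzyl bonds at O5, O3' and O5' are cut. Every hydroxyl of 25 except the C3 enol is carried as a benzyl ether, so one neutral hydrogenolysis at the end frees them without touching the three methyl ethers.

**24 to 22.** The C3–O bond is cut. The 3-hydroxy enol is the most fragile function, so it is made last among the skeletal oxygens. The forward reaction is epoxidation of C2=C3 and acid opening of epoxide 23. It should not meet a free phenol, which is why O5 is benzylated in 22.

**22 back to 17 (through 21, 20 and 18).** The C8–O bond is cut para to the C5 hydroxyl. C8 cannot carry its oxygen through the ring-forming step, because a second oxygen flanking the aryne would cancel the polarisation that controls it. In 18 the free 5-hydroxyl is the one group that directs a para-hydroxylation to C8 (Elbs oxidation through sulfate 19). The resulting 5,8-diol 20 is methylated at O8 only, because O5–H is chelated to C4=O, and O5 is then benzylated again. Phenol 18 comes from 17 by chelation-selective loss of the peri benzyl group. Freeing and recapping O5 costs two steps, but it turns the protecting-group position into the directing group for C8.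

**17 to 7 and 14.** This is the key disconnection: C8a–O1, C4a–C4 and O1–C2 are cut, so ring C is taken apart completely. It gives two fragments of similar size: silyl triflate 7 (the source of aryne 15) and arylpropiolic acid 14, which supplies O1, C4, C3, C2 and ring B. In the forward direction the carboxylate oxygen must add to C8a, the acyl group must move to C4a (giving ynone 16), and the phenoxide must close onto the alkyne. The cut is made here because it is convergent, forms three bonds in one operation, needs no redox adjustment of ring C, and its regiochemistry is set by the single benzyloxy group next to the aryne.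

**7 back to 1 (through 6, 5, 4 and 2).** The C–Si bond and the O-substituents are cut. Silicon must sit between the triflate oxygen and the benzyloxy oxygen, not beside the methoxy group. A benzyl ether and a methyl ether are equally weak co-directors, so lithiating a ring that already carries the benzyl group could not tell the two positions flanking the directing group apart. Silicon is therefore introduced on the symmetric bis-carbamate 2 (through aryllithium 3), where the position between the two strong directors is unique. The two oxygens are differentiated only afterwards (5 to 6 to 7), at a stage where either oxygen gives the same compound.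

**14 back to 8 (through 12, 11, 10 and 9).** The bond between the alkyne and the carboxyl carbon is cut (carboxylation of acetylide 13). The alkyne carbon comes from one-carbon homologation of aldehyde 11 (Corey–Fuchs), and 11 comes from acid 8 by benzylation and adjustment of the oxidation level.

## Alternatives that were turned down

**Alternative 1:** Ring C is opened at C3–C4. The precursor is dialdehyde A2, a pentasubstituted salicylaldehyde O-alkylated at O1 by a 2-aryl-2-oxyacetaldehyde unit. A carbene organocatalyst turns one formyl group into an acyl-anion equivalent that adds to the other, giving the trans-3-hydroxychroman-4-one A1.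
- For: the C3 hydroxyl arrives with the ring, and ring A enters with O8 already methylated. No late C–H oxidation and no freeing and recapping of O5 are needed, and the conditions are mild. On these points it is stronger than the chosen route.
- Against: A1 is a dihydroflavonol. Its two stereocentres are made only to be erased by an extra dehydrogenation at C2–C3.
- Against: the crossed aldehyde–aldehyde benzoin is biased the wrong way. The unhindered aliphatic formyl group of A2 should form the acyl-anion equivalent faster than the aromatic one, which is flanked by two ortho oxygens and deactivated by three donors. That sense of addition gives the 4-hydroxy-3-ketone.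
- Against: the α-aryl-α-aryloxy aldehyde is strongly C–H acidic and prone to aldol side reactions under the basic catalyst. A2 also needs a separately built, fully differentiated tetraoxygenated benzaldehyde, which is longer than the route to 7.
- Comparison: the chosen strategy gives the aromatic ring C directly at the right oxidation level, from two fragments of five steps each, in a closure whose regiochemistry is set by one substituent.

**Alternative 2:** Ring A is cut at C6–C7 and made last. The precursor is the tetrasubstituted 4-pyranone A4, with an acetyl group on the future C4a and a methoxyacetate side chain on the future C8a. A non-nucleophilic base would form the methyl enolate, which attacks the ester (Claisen condensation); the new ring aromatises to the 5,7-diol A3.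
- For: the A-ring pattern (5-OH, 7-OH, 8-OMe) follows unambiguously from the chain, and the C3 oxygen is already in place. After A3 only a selective 7-O-methylation and a hydrogenolysis remain. In the late stage this is clearly shorter than the chosen route.
- Against: the burden moves to A4, a 4-pyranone with four different substituents, whose synthesis would be longer than the whole chosen route.
- Against: the most acidic proton of A4 is the doubly activated CH of the side chain, not the acetyl methyl, so the first equivalent of base makes an anion that cannot close ring A.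
- Against: 3-acyl-4-pyranones are strongly electrophilic at C2 and C6, so enolates and bases can add to or open the pyranone instead of condensing.
- Comparison: the chosen strategy accepts a longer late stage in exchange for simple precursors and a ring closure of a known type.

**Alternative 3:** Ring C is cut at C4–C4a. The precursor is the Z-configured 3-aryloxy-3-arylacrylic acid A6. After activation in a strongly acidic dehydrating medium it acylates the phenoxy ring at the only free position ortho to oxygen (Friedel–Crafts), giving flavone A5.
- For: the ring-closure regiochemistry is unambiguous, and ring A enters fully oxygenated. A5 is identical with compound 22, so this route would join the chosen one after step 15 and make steps 12–15 unnecessary. On late-stage step economy it is stronger.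
- Against: the closure runs in strong acid on a substrate with three benzyl ethers on electron-rich rings. Debenzylation, benzyl-cation re-alkylation of the rings, and retro-addition of the aryloxy acrylate are all to be expected.
- Against: the acid must have the aryloxy and carboxyl groups cis, which the oxa-Michael addition that makes it does not guarantee.
- Against: the 1,2,3,5-tetraoxygenated phenol needed for A6, with three different O-substituents, moves the C8-oxygenation problem into a precursor of about the same length as the sequence it saves.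
- Comparison: the chosen key step runs under basic fluoride conditions in which benzyl ethers are inert, has no alkene-geometry requirement, and starts from a symmetric phenol.

Key step: step 11

## Route

Remark on the chemistry: compounds 1 and 8 are taken as purchasable. Epoxide 23 is racemic and drawn as one enantiomer; the target has no stereocentre.

Step 1
Reactants: 1 5-methoxybenzene-1,3-diol
Product: 2 5-methoxy-1,3-phenylene bis(N,N-diethylcarbamate)
Conditions: ClC(O)NEt2 (2.4 equiv), K2CO3, MeCN, reflux
Reagents that add atoms: N,N-diethylcarbamoyl chloride, CCN(CC)C(=O)Cl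
Why: O-carbamoylation of both phenols (Schotten–Baumann-type acylation); the two diethylcarbamates are the strongest oxygen-based directors for ortho-lithiation and keep the ring symmetric about C2.

Step 2
Reactants: 2 5-methoxy-1,3-phenylene bis(N,N-diethylcarbamate)
Product: 4 5-methoxy-2-(trimethylsilyl)-1,3-phenylene bis(N,N-diethylcarbamate), via aryllithium 3 (not isolated)
Conditions: s-BuLi, TMEDA, THF, −78 °C; Me3SiCl, −78 °C → rt
Reagents that add atoms: chlorotrimethylsilane, C[Si](C)(C)Cl
Why: Directed ortho-metalation; the position between the two carbamates is flanked by both directing carbonyl groups and should be deprotonated in preference to the positions beside the weaker methoxy director. At −78 °C aryllithium 3 does not undergo anionic Fries rearrangement and is silylated.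

Step 3
Reactants: 4 5-methoxy-2-(trimethylsilyl)-1,3-phenylene bis(N,N-diethylcarbamate)
Product: 5 5-methoxy-2-(trimethylsilyl)benzene-1,3-diol
Conditions: LiAlH4 (excess), THF, 0 °C → reflux; aq. potassium sodium tartrate, pH 7
Reagents that add atoms: none
Why: Hydride reduction of the aryl carbamates releases both phenoxides and the N-methylamine; the aryl–silicon bond is inert to LiAlH4, and a neutral work-up avoids ipso-protodesilylation of the electron-rich arylsilane.

Step 4
Reactants: 5 5-methoxy-2-(trimethylsilyl)benzene-1,3-diol
Product: 6 3-(benzyloxy)-5-methoxy-2-(trimethylsilyl)phenol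
Conditions: BnBr (1.0 equiv), K2CO3, MeCN, 40 °C; recovered 5 recycled
Reagents that add atoms: benzyl bromide, BrCc1ccccc1
Why: Williamson etherification; the two hydroxyls of 5 are equivalent, so one equivalent of benzyl bromide should give mainly monoether 6 beside recoverable 5 and the separable diether, and either oxygen leads to the same compound.

Step 5
Reactants: 6 3-(benzyloxy)-5-methoxy-2-(trimethylsilyl)phenol
Product: 7 3-(benzyloxy)-5-methoxy-2-(trimethylsilyl)phenyl trifluoromethanesulfonate
Conditions: Tf2O, pyridine, CH2Cl2, 0 °C
Reagents that add atoms: trifluoromethanesulfonic anhydride, O=S(=O)(OS(=O)(=O)C(F)(F)F)C(F)(F)F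
Why: O-sulfonylation of the remaining phenol gives the o-silylaryl triflate; no free hydroxyl is left that could trigger aryne release before fluoride is added.

Step 6
Reactants: 8 3,5-dihydroxy-4-methoxybenzoic acid
Product: 9 benzyl 3,5-bis(benzyloxy)-4-methoxybenzoate
Conditions: BnBr (3.3 equiv), K2CO3, DMF, 60 °C
Reagents that add atoms: benzyl bromide, BrCc1ccccc1
Why: Exhaustive O-benzylation (Williamson etherification of both phenols and alkylation of the carboxylate).

Step 7
Reactants: 9 benzyl 3,5-bis(benzyloxy)-4-methoxybenzoate
Product: 10 [3,5-bis(benzyloxy)-4-methoxyphenyl]methanol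
Conditions: LiAlH4, THF, 0 °C → rt
Reagents that add atoms: none
Why: Hydride reduction of the ester to the benzylic alcohol; aryl benzyl ethers are untouched.

Step 8
Reactants: 10 [3,5-bis(benzyloxy)-4-methoxyphenyl]methanol
Product: 11 3,5-bis(benzyloxy)-4-methoxybenzaldehyde
Conditions: activated MnO2, CH2Cl2, rt
Reagents that add atoms: none
Why: Selective oxidation of a benzylic alcohol to the aldehyde with MnO2, which does not over-oxidise.

Step 9
Reactants: 11 3,5-bis(benzyloxy)-4-methoxybenzaldehyde
Product: 12 1,3-bis(benzyloxy)-5-(2,2-dibromoethenyl)-2-methoxybenzene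
Conditions: CBr4, PPh3, CH2Cl2, 0 °C
Reagents that add atoms: tetrabromomethane, BrC(Br)(Br)Br
Why: First stage of the Corey–Fuchs homologation; the dibromomethylene ylide formed from CBr4 and PPh3 olefinates the aldehyde (Wittig-type).

Step 10
Reactants: 12 1,3-bis(benzyloxy)-5-(2,2-dibromoethenyl)-2-methoxybenzene
Product: 14 3-[3,5-bis(benzyloxy)-4-methoxyphenyl]prop-2-ynoic acid, via lithium acetylide 13 (not isolated)
Conditions: n-BuLi (2.2 equiv), THF, −78 °C; CO2, −78 °C → rt; aq. HCl
Reagents that add atoms: carbon dioxide, O=C=O
Why: Second stage of Corey–Fuchs; Br/Li exchange and Fritsch–Buttenberg–Wiechell rearrangement give the alkyne, the second equivalent of n-BuLi gives acetylide 13, and carboxylation followed by acidification gives the acid.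

Step 11
Reactants: 7 3-(benzyloxy)-5-methoxy-2-(trimethylsilyl)phenyl trifluoromethanesulfonate (1.3 equiv); 14 3-[3,5-bis(benzyloxy)-4-methoxyphenyl]prop-2-ynoic acid
Product: 17 5-(benzyloxy)-2-[3,5-bis(benzyloxy)-4-methoxyphenyl]-7-methoxy-4H-chromen-4-one, via aryne 15 (not isolated), via hydroxyaryl ynone 16 (not isolated)
Conditions: CsF (4 equiv), THF, 125 °C, sealed tube
Reagents that add atoms: none
Why: Fluoride attacks silicon of 7 and expels triflate, releasing aryne 15. The cesium carboxylate of 14 adds through oxygen to the aryne carbon remote from the benzyloxy group (the future C8a), so the aryl anion develops at the future C4a beside the inductively withdrawing C5–O bond, which is the usual selectivity of 3-alkoxyarynes. The anion attacks the neighbouring ester carbonyl through a four-membered transition state (a Fries-type O-to-C acyl shift), forming C4a–C4 and giving the phenoxide of ynone 16. That phenoxide adds to the ynone β-carbon in a 6-endo-dig oxa-Michael closure (O1–C2), and protonation at C3 completes the pyranone ring C. The closest known reaction type is aryne insertion into the C–O bond of carboxylic acids to give o-hydroxyaryl ketones, which with arylpropiolic acids runs on to flavones. No stereocentre is formed. The step needs three selectivities: aryne regiochemistry, secured by the single alkoxy group flanking the triple bond (the methoxy group is not adjacent and has little influence); acyl transfer faster than protonation of the aryl anion, favoured by the aprotic medium and excess CsF, which binds HF; and 6-endo over 5-exo closure, favoured by the polarisation of the aryl ynone.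

Step 12
Reactants: 17 5-(benzyloxy)-2-[3,5-bis(benzyloxy)-4-methoxyphenyl]-7-methoxy-4H-chromen-4-one
Product: 18 2-[3,5-bis(benzyloxy)-4-methoxyphenyl]-5-hydroxy-7-methoxy-4H-chromen-4-one
Conditions: MgBr2·OEt2 (3 equiv), toluene–Et2O, 80 °C; aq. HCl
Reagents that add atoms: none
Why: Chelation-controlled ether cleavage; divalent magnesium bound between C4=O and O5 activates only the peri benzyl ether towards bromide attack at the benzylic carbon, and the B-ring benzyl ethers have no such chelate.

Step 13
Reactants: 18 2-[3,5-bis(benzyloxy)-4-methoxyphenyl]-5-hydroxy-7-methoxy-4H-chromen-4-one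
Product: 20 2-[3,5-bis(benzyloxy)-4-methoxyphenyl]-5,8-dihydroxy-7-methoxy-4H-chromen-4-one, via aryl sulfate 19 (not isolated)
Conditions: K2S2O8, aq. KOH, pyridine, 15–20 °C; then 2 M HCl, dioxane, 80 °C, Ar
Reagents that add atoms: potassium peroxodisulfate, [K+].[K+].[O-]S(=O)(=O)OOS(=O)(=O)[O-]
Why: Elbs persulfate oxidation; the phenoxide attacks the peroxide oxygen through its para carbon C8 (also activated by the ortho 7-methoxy group) to give sulfate 19, which acid hydrolyses to the hydroquinone. Ring B has no free phenol and should not react.

Step 14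
Reactants: 20 2-[3,5-bis(benzyloxy)-4-methoxyphenyl]-5,8-dihydroxy-7-methoxy-4H-chromen-4-one
Product: 21 2-[3,5-bis(benzyloxy)-4-methoxyphenyl]-5-hydroxy-7,8-dimethoxy-4H-chromen-4-one
Conditions: Me2SO4 (1.05 equiv), K2CO3, acetone, 40 °C, Ar
Reagents that add atoms: dimethyl sulfate, COS(=O)(=O)OC
Why: Williamson O-methylation; the 5-hydroxyl is hydrogen-bonded to C4=O and far less nucleophilic than the 8-hydroxyl, so one equivalent should methylate O8 only. The inert atmosphere keeps the hydroquinone from oxidising to the 5,8-quinone.

Step 15
Reactants: 21 2-[3,5-bis(benzyloxy)-4-methoxyphenyl]-5-hydroxy-7,8-dimethoxy-4H-chromen-4-one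
Product: 22 5-(benzyloxy)-2-[3,5-bis(benzyloxy)-4-methoxyphenyl]-7,8-dimethoxy-4H-chromen-4-one
Conditions: BnBr, K2CO3, KI (cat.), DMF, 80 °C
Reagents that add atoms: benzyl bromide, BrCc1ccccc1
Why: Williamson benzylation of the chelated 5-hydroxyl under forcing conditions; capping it removes the free phenol and the hydrogen bond to C4=O before the dioxirane oxidation.

Step 16
Reactants: 22 5-(benzyloxy)-2-[3,5-bis(benzyloxy)-4-methoxyphenyl]-7,8-dimethoxy-4H-chromen-4-one
Product: 24 5-(benzyloxy)-2-[3,5-bis(benzyloxy)-4-methoxyphenyl]-3-hydroxy-7,8-dimethoxy-4H-chromen-4-one, via epoxide 23 (not isolated)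
Conditions: DMDO (acetone), CH2Cl2, 0 °C → rt, dark; then p-TsOH (cat.), CH2Cl2, rt
Reagents that add atoms: dimethyldioxirane, CC1(C)OO1
Why: Dioxirane epoxidation of the flavone C2=C3 bond, then acid-catalysed opening of epoxide 23 at C2 (cation stabilised by O1 and the aryl group) and loss of H3 give the 3-hydroxyflavone, a known flavone-to-flavonol sequence. The two stereocentres of racemic 23 vanish when ring C regains its unsaturation.

Step 17
Reactants: 24 5-(benzyloxy)-2-[3,5-bis(benzyloxy)-4-methoxyphenyl]-3-hydroxy-7,8-dimethoxy-4H-chromen-4-one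
Product: 25 2-(3,5-dihydroxy-4-methoxyphenyl)-3,5-dihydroxy-7,8-dimethoxy-4H-chromen-4-one
Conditions: H2 (1 atm), 10% Pd/C, EtOAc–MeOH, rt
Reagents that add atoms: none
Why: Catalytic hydrogenolysis cleaves the three aryl benzyl ethers; the methyl ethers and the flavonol core are stable under these conditions.

## Compound list

1 | 5-methoxybenzene-1,3-diol (5-methoxyresorcinol) | COc1cc(O)cc(O)c1 | starting material
2 | 5-methoxy-1,3-phenylene bis(N,N-diethylcarbamate) | CCN(CC)C(=O)Oc1cc(OC)cc(OC(=O)N(CC)CC)c1 | intermediate
3 | [2,6-bis(diethylcarbamoyloxy)-4-methoxyphenyl]lithium | [Li]c1c(OC(=O)N(CC)CC)cc(OC)cc1OC(=O)N(CC)CC | intermediate (not isolated)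
4 | 5-methoxy-2-(trimethylsilyl)-1,3-phenylene bis(N,N-diethylcarbamate) | CCN(CC)C(=O)Oc1cc(OC)cc(OC(=O)N(CC)CC)c1[Si](C)(C)C | intermediate
5 | 5-methoxy-2-(trimethylsilyl)benzene-1,3-diol | COc1cc(O)c([Si](C)(C)C)c(O)c1 | intermediate
6 | 3-(benzyloxy)-5-methoxy-2-(trimethylsilyl)phenol | COc1cc(O)c([Si](C)(C)C)c(OCc2ccccc2)c1 | intermediate
7 | 3-(benzyloxy)-5-methoxy-2-(trimethylsilyl)phenyl trifluoromethanesulfonate | COc1cc(OCc2ccccc2)c([Si](C)(C)C)c(OS(=O)(=O)C(F)(F)F)c1 | intermediate
8 | 3,5-dihydroxy-4-methoxybenzoic acid | COc1c(O)cc(C(=O)O)cc1O | starting material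
9 | benzyl 3,5-bis(benzyloxy)-4-methoxybenzoate | COc1c(OCc2ccccc2)cc(C(=O)OCc2ccccc2)cc1OCc1ccccc1 | intermediate
10 | [3,5-bis(benzyloxy)-4-methoxyphenyl]methanol | COc1c(OCc2ccccc2)cc(CO)cc1OCc1ccccc1 | intermediate
11 | 3,5-bis(benzyloxy)-4-methoxybenzaldehyde | COc1c(OCc2ccccc2)cc(C=O)cc1OCc1ccccc1 | intermediate
12 | 1,3-bis(benzyloxy)-5-(2,2-dibromoethenyl)-2-methoxybenzene | COc1c(OCc2ccccc2)cc(C=C(Br)Br)cc1OCc1ccccc1 | intermediate
13 | {[3,5-bis(benzyloxy)-4-methoxyphenyl]ethynyl}lithium | [Li]C#Cc1cc(OCc2ccccc2)c(OC)c(OCc2ccccc2)c1 | intermediate (not isolated)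
14 | 3-[3,5-bis(benzyloxy)-4-methoxyphenyl]prop-2-ynoic acid | COc1c(OCc2ccccc2)cc(C#CC(=O)O)cc1OCc1ccccc1 | intermediate
15 | 3-(benzyloxy)-5-methoxybenzyne (3-(benzyloxy)-5-methoxy-1,2-didehydrobenzene) | COC1=CC#CC(OCc2ccccc2)=C1 | intermediate (not isolated)
16 | 1-[2-(benzyloxy)-6-hydroxy-4-methoxyphenyl]-3-[3,5-bis(benzyloxy)-4-methoxyphenyl]prop-2-yn-1-one (present as its cesium phenoxide) | COc1cc(O)c(C(=O)C#Cc2cc(OCc3ccccc3)c(OC)c(OCc3ccccc3)c2)c(OCc2ccccc2)c1 | intermediate (not isolated)
17 | 5-(benzyloxy)-2-[3,5-bis(benzyloxy)-4-methoxyphenyl]-7-methoxy-4H-chromen-4-one | COc1cc(OCc2ccccc2)c2c(=O)cc(-c3cc(OCc4ccccc4)c(OC)c(OCc4ccccc4)c3)oc2c1 | intermediate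
18 | 2-[3,5-bis(benzyloxy)-4-methoxyphenyl]-5-hydroxy-7-methoxy-4H-chromen-4-one | COc1cc(O)c2c(=O)cc(-c3cc(OCc4ccccc4)c(OC)c(OCc4ccccc4)c3)oc2c1 | intermediate
19 | potassium 2-[3,5-bis(benzyloxy)-4-methoxyphenyl]-5-hydroxy-7-methoxy-4-oxo-4H-chromen-8-yl sulfate | COc1cc(O)c2c(=O)cc(-c3cc(OCc4ccccc4)c(OC)c(OCc4ccccc4)c3)oc2c1OS(=O)(=O)[O-].[K+] | intermediate (not isolated)
20 | 2-[3,5-bis(benzyloxy)-4-methoxyphenyl]-5,8-dihydroxy-7-methoxy-4H-chromen-4-one | COc1cc(O)c2c(=O)cc(-c3cc(OCc4ccccc4)c(OC)c(OCc4ccccc4)c3)oc2c1O | intermediate
21 | 2-[3,5-bis(benzyloxy)-4-methoxyphenyl]-5-hydroxy-7,8-dimethoxy-4H-chromen-4-one | COc1cc(O)c2c(=O)cc(-c3cc(OCc4ccccc4)c(OC)c(OCc4ccccc4)c3)oc2c1OC | intermediate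
22 | 5-(benzyloxy)-2-[3,5-bis(benzyloxy)-4-methoxyphenyl]-7,8-dimethoxy-4H-chromen-4-one | COc1cc(OCc2ccccc2)c2c(=O)cc(-c3cc(OCc4ccccc4)c(OC)c(OCc4ccccc4)c3)oc2c1OC | intermediate
23 | 2,3-epoxide of 22: 6-(benzyloxy)-1a-[3,5-bis(benzyloxy)-4-methoxyphenyl]-3,4-dimethoxy-1a,7a-dihydro-7H-oxireno[2,3-b]chromen-7-one (racemic, cis-fused, one enantiomer drawn) | COc1cc(OCc2ccccc2)c2C(=O)[C@@H]5O[C@]5(c3cc(OCc4ccccc4)c(OC)c(OCc4ccccc4)c3)Oc2c1OC | intermediate (not isolated)
24 | 5-(benzyloxy)-2-[3,5-bis(benzyloxy)-4-methoxyphenyl]-3-hydroxy-7,8-dimethoxy-4H-chromen-4-one | COc1cc(OCc2ccccc2)c2c(=O)c(O)c(-c3cc(OCc4ccccc4)c(OC)c(OCc4ccccc4)c3)oc2c1OC | intermediate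
25 | 2-(3,5-dihydroxy-4-methoxyphenyl)-3,5-dihydroxy-7,8-dimethoxy-4H-chromen-4-one | COc1cc(O)c2c(=O)c(O)c(-c3cc(O)c(OC)c(O)c3)oc2c1OC | target

## Step count and least certain steps

Total: 17 steps. Longest linear sequence: 12 steps (steps 1–5, then 11–17; the branch through steps 6–10 is equally long).

**Step 11 (key step).** Several processes can divert the sequence. The aryl anion may be protonated (by HF-derived species or by the benzylic CH2 of the neighbouring ether) before the acyl shift, which stops at a simple aryl ester. The propiolic acid may lose CO2 at 125 °C. The phenoxide of 16 may be arylated by a second aryne. Ring closure may go 5-exo to an aurone. Fallback: starting from aldehyde 11, a Claisen–Schmidt condensation (KOH, EtOH) with 1-[2-(benzyloxy)-6-hydroxy-4-methoxyphenyl]ethan-1-one F2 should give (E)-1-[2-(benzyloxy)-6-hydroxy-4-methoxyphenyl]-3-[3,5-bis(benzyloxy)-4-methoxyphenyl]prop-2-en-1-one F3. F2 is made from purchasable 1-(2,6-dihydroxy-4-methoxyphenyl)ethan-1-one F1 with one equivalent of BnBr and K2CO3; the second hydroxyl stays chelated. Oxidative cyclisation of F3 with catalytic I2 in DMSO at 120 °C rejoins the route at 17. If the HI formed there removes the peri benzyl group, the product is 18, the next compound of the route.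

**Step 13.** Low conversion is to be expected: the lipophilic substrate dissolves poorly in the alkaline aqueous phase, sulfate radicals can degrade the electron-rich rings, and hydroxide can open the pyranone. Fallback: starting from 18, oxidation of the phenol with PhI(OCOCF3)2 in aqueous MeCN to the para-quinone 2-[3,5-bis(benzyloxy)-4-methoxyphenyl]-7-methoxy-4H-chromene-4,5,8-trione F4, then reduction with Na2S2O4, rejoins the route at 20.

**Step 16.** The dioxirane may oxidise the trioxygenated rings or the benzylic C–H bonds of the benzyl ethers faster than the rather electron-poor enone, or epoxidation may stay incomplete. Fallback: starting from 22, deprotonation at C3 with LDA in THF at −78 °C and trapping with B(OMe)3 gives dimethyl {5-(benzyloxy)-2-[3,5-bis(benzyloxy)-4-methoxyphenyl]-7,8-dimethoxy-4-oxo-4H-chromen-3-yl}boronate F5. Oxidation of the C–B bond with H2O2 in AcOH rejoins the route at 24.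

**Step 12.** The selectivity may erode, with partial loss of the B-ring benzyl groups, or the cleavage may stall. Fallback: starting from 17, hydrogenolysis of all three benzyl ethers (H2, Pd/C) gives 2-(3,5-dihydroxy-4-methoxyphenyl)-5-hydroxy-7-methoxy-4H-chromen-4-one F6. Benzylation with two equivalents of BnBr and K2CO3 in acetone then alkylates only the two non-chelated B-ring phenols and rejoins the route at 18.

**Step 3.** The two carbamates flank a bulky silyl group and may resist hydride attack, and prolonged heating or an acidic work-up risks loss of silicon. Fallback: starting from 1, isopropyl isocyanate with catalytic Et3N gives 5-methoxy-1,3-phenylene bis(N-isopropylcarbamate) F7. N-silylation and ortho-lithiation (t-BuMe2SiOTf, TMEDA; n-BuLi, −78 °C) followed by Me3SiCl give 5-methoxy-2-(trimethylsilyl)-1,3-phenylene bis(N-isopropylcarbamate) F8. Its carbamates are removed by base-induced elimination (DBU, Et2NH, MeCN, 40 °C), which rejoins the route at 5.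

## Further compounds

F1 | step 11 | 1-(2,6-dihydroxy-4-methoxyphenyl)ethan-1-one | COc1cc(O)c(C(C)=O)c(O)c1
F2 | step 11 | 1-[2-(benzyloxy)-6-hydroxy-4-methoxyphenyl]ethan-1-one | COc1cc(O)c(C(C)=O)c(OCc2ccccc2)c1
F3 | step 11 | (E)-1-[2-(benzyloxy)-6-hydroxy-4-methoxyphenyl]-3-[3,5-bis(benzyloxy)-4-methoxyphenyl]prop-2-en-1-one | COc1cc(O)c(C(=O)/C=C/c2cc(OCc3ccccc3)c(OC)c(OCc3ccccc3)c2)c(OCc2ccccc2)c1
F4 | step 13 | 2-[3,5-bis(benzyloxy)-4-methoxyphenyl]-7-methoxy-4H-chromene-4,5,8-trione | COC1=CC(=O)C2=C(OC(c3cc(OCc4ccccc4)c(OC)c(OCc4ccccc4)c3)=CC2=O)C1=O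
F5 | step 16 | dimethyl {5-(benzyloxy)-2-[3,5-bis(benzyloxy)-4-methoxyphenyl]-7,8-dimethoxy-4-oxo-4H-chromen-3-yl}boronate | COB(OC)c1c(-c2cc(OCc3ccccc3)c(OC)c(OCc3ccccc3)c2)oc2c(OC)c(OC)cc(OCc3ccccc3)c2c1=O
F6 | step 12 | 2-(3,5-dihydroxy-4-methoxyphenyl)-5-hydroxy-7-methoxy-4H-chromen-4-one | COc1cc(O)c2c(=O)cc(-c3cc(O)c(OC)c(O)c3)oc2c1
F7 | step 3 | 5-methoxy-1,3-phenylene bis(N-isopropylcarbamate) | CC(C)NC(=O)Oc1cc(OC)cc(OC(=O)NC(C)C)c1
F8 | step 3 | 5-methoxy-2-(trimethylsilyl)-1,3-phenylene bis(N-isopropylcarbamate) | CC(C)NC(=O)Oc1cc(OC)cc(OC(=O)NC(C)C)c1[Si](C)(C)C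
A1 | alternative 1 | trans-5-(benzyloxy)-2-[3,5-bis(benzyloxy)-4-methoxyphenyl]-3-hydroxy-7,8-dimethoxychroman-4-one (racemic, one enantiomer drawn) | O=C1[C@@H](O)[C@H](c2cc(OCc3ccccc3)c(OC)c(OCc3ccccc3)c2)Oc2c(OC)c(OC)cc(OCc3ccccc3)c12
A2 | alternative 1 | 6-(benzyloxy)-2-{1-[3,5-bis(benzyloxy)-4-methoxyphenyl]-2-oxoethoxy}-3,4-dimethoxybenzaldehyde (racemic) | O=CC(Oc1c(OC)c(OC)cc(OCc2ccccc2)c1C=O)c1cc(OCc2ccccc2)c(OC)c(OCc2ccccc2)c1
A3 | alternative 2 | 3-(benzyloxy)-2-[3,5-bis(benzyloxy)-4-methoxyphenyl]-5,7-dihydroxy-8-methoxy-4H-chromen-4-one | COc1c(O)cc(O)c2c(=O)c(OCc3ccccc3)c(-c3cc(OCc4ccccc4)c(OC)c(OCc4ccccc4)c3)oc12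
A4 | alternative 2 | methyl 2-{3-acetyl-5-(benzyloxy)-6-[3,5-bis(benzyloxy)-4-methoxyphenyl]-4-oxo-4H-pyran-2-yl}-2-methoxyacetate (racemic) | COC(=O)C(OC)c1oc(-c2cc(OCc3ccccc3)c(OC)c(OCc3ccccc3)c2)c(OCc2ccccc2)c(=O)c1C(C)=O
A5 | alternative 3 | 5-(benzyloxy)-2-[3,5-bis(benzyloxy)-4-methoxyphenyl]-7,8-dimethoxy-4H-chromen-4-one (identical with 22) | COc1cc(OCc2ccccc2)c2c(=O)cc(-c3cc(OCc4ccccc4)c(OC)c(OCc4ccccc4)c3)oc2c1OC
A6 | alternative 3 | (Z)-3-[5-(benzyloxy)-2,3-dimethoxyphenoxy]-3-[3,5-bis(benzyloxy)-4-methoxyphenyl]prop-2-enoic acid | OC(=O)/C=C(\Oc1cc(OCc2ccccc2)cc(OC)c1OC)c1cc(OCc2ccccc2)c(OC)c(OCc2ccccc2)c1
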